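Late in a run the useful unit is the pool: target and isomer of the product B counted together, because the step between them moves material inside the pool and adds nothing to it. What remains to reckon is the pool against isomer of the product A.

| flask | substrate | reagent | remark | time |
|---|---|---|---|---|
| cedar | 0.10 M (fed, over 15 s) | 0.25 M | run made earlier; the fed solution adds 0.50 times the starting volume |  |
| flask | 0.10 M (fed, over 15 s) | 0.500 M | the fed solution adds 0.50 times the starting volume | 5.0 min |

cedar run (percent of the substrate charged)

| time / s | target / % | isomer of the product A / % |
|---|---|---|
| 10.0 | 1.8 | 0.4 |
| 15.0 | 3.9 | 1.4 |
| 30.0 | 7.4 | 3.0 |

(standard deviation of a reading: 0.3 percentage points)

- amounts are per litre of the starting volume; all of the dose is in the solution fed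
- the numbers in the tables scatter with a standard deviation of 0.3 percentage points
- on the list of suspects stand: substrate + reagent -> isomer of the product A; substrate + reagent -> target; target <-> isomer of the product B
- percentages count the whole charge, also what has not yet gone in

- the target in the flask at 5.0 min, as a percentage of the substrate charged
- the isomer of the product A in the flask at 5.0 min, as a percentage of the substrate charged
- the substrate in the flask at 5.0 min, as a percentage of the substrate charged
- the isomer of the product B in the flask at 5.0 min, as a percentage of the substrate charged
- concentration of reagent at 5.0 min, in M

The cedar run and the flask look nearly the same, with one substrate charge and one feed, but the flask starts with twice the reagent. On the list of suspects both routes out of substrate take substrate and reagent together, so more reagent speeds both by one factor and leaves their ratio alone. Count target as the whole pool at the two earliest cedar readings, a simplification, since isomer of the product B goes unread there. The readings at 10.0 s and 15.0 s, summed to thin the scatter, then give s = 24.0%, the branch share: the fraction of converted substrate that becomes isomer of the product A. It is a reading and carries their scatter.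

So I expect the two flasks to part in pace, not in split. Substrate is the limiting reagent in the flask, at 0.10 M against 0.500 M, and the flask runs ten times as long as cedar's last reading. My reckoning therefore puts isomer of the product A near 24.0% of the charge, an estimate with the scatter of that reading, and reagent no lower than 0.267 M, where one reagent per substrate leaves it when the whole charge has reacted.

The forecast gives 32% target, 22% isomer of the product A, 6% substrate, 40% isomer of the product B and 0.271 M reagent. On the split inside the pool it warns that “K is unknown from these runs, so it is very uncertain”.

    substrate + reagent → isomer of the product A (k = 0.0106 /M/s)
    substrate + reagent → target (k = 0.0311 /M/s)
    target ⇌ isomer of the product B (K = 1.40, k = 0.0366 /s)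

The flask gives 30.4% target, 24.6% isomer of the product A, 41.9% isomer of the product B, 3.09% substrate and 0.269 M reagent. Applied to what has converted, s gives 23.3% isomer of the product A. For the neighbour with 0.40 M substrate it gives 20.7% against that flask's 21.9%. The flask is near rest, not at it: isomer of the product B over target already stands at 1.38, against K3 of 1.4. At ten times the time substrate reaches 0%, and s sends 0.74 percentage points of that remainder to isomer of the product A, which ends at 25.4%, with target 31.1% and isomer of the product B 43.5%.

The earlier runs and the new flask were generated by integration with constants of no real substance, noise included.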